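The chroman is cut across its pyran ring at O1–C2 and C3–C4. The aryl half, O1–C8a–C4a–C4, is a latent ortho-quinone methide whose carbonyl oxygen lies next to the C8 acetyl, giving a bidentate handle for a chiral Lewis acid. The C2–C3 half is an isobutenyl unit whose C3 oxygen is carried as boron. One asymmetric oxa-[4+2] cycloaddition of this heterodiene to 2-methylprop-1-enyl-Bpin closes the dihydropyran, forms both ring bonds and sets C3. Its precursor is a 3-(hydroxymethyl)-2-hydroxyacetophenone with both remaining phenols benzylated, three steps from phloroacetophenone. C–B oxidation, hydrogenolysis and site-selective C5-O-geranylation finish the route.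

Key step: step 4

Remark on the chemistry: the target is read as the (3R)-chroman-3-ol with the geranyl ether on O5 (para to the acetyl) and the free, hydrogen-bonded phenol on C7. The sense of induction in step 4 cannot be predicted with confidence, so the ligand antipode that delivers the 3R boronate is to be fixed by a trial run; (S,S) is written as the first choice.

Step 1
Reactants: 1 2,4,6-trihydroxyacetophenone; 2 benzyl bromide
Product: 3 1-[2,4-bis(benzyloxy)-6-hydroxyphenyl]ethanone
Conditions: BnBr (2.1 equiv in total), K2CO3 (2.2 equiv), DMF, rt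
Reagents that add atoms: benzyl bromide (second equivalent), BrCc1ccccc1
Why: Twofold Williamson ether synthesis in which two molecules of benzyl bromide are consumed; the phenol hydrogen-bonded to the acetyl carbonyl is the least acidic and least nucleophilic, so alkylation should stop at the 4,6-dibenzyl ether.

Step 2
Reactants: 3 1-[2,4-bis(benzyloxy)-6-hydroxyphenyl]ethanone
Product: 4 1-[4,6-bis(benzyloxy)-3-formyl-2-hydroxyphenyl]ethanone
Conditions: anhydrous MgCl2, Et3N, (CH2O)n, MeCN, reflux; then 1 M HCl
Reagents that add atoms: paraformaldehyde (as formaldehyde), C=O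
Why: Casnati–Skattebøl magnesium-mediated ortho-formylation; the magnesium phenoxide delivers formaldehyde to the only free carbon ortho to the phenol, which is also activated by both benzyloxy groups, and a second formaldehyde takes the hydride from the benzylic alkoxide to give the aldehyde.

Step 3
Reactants: 4 1-[4,6-bis(benzyloxy)-3-formyl-2-hydroxyphenyl]ethanone
Product: 5 1-[4,6-bis(benzyloxy)-2-hydroxy-3-(hydroxymethyl)phenyl]ethanone
Conditions: NaBH4 (0.5 equiv), THF/MeOH, −10 to 0 °C; aq. NH4Cl; used without acidic chromatography
Reagents that add atoms: none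
Why: Chemoselective borohydride reduction; the aldehyde is far more electrophilic than the di-ortho-substituted, chelated aryl methyl ketone, and low temperature with a neutral work-up should protect the acid-labile electron-rich salicyl alcohol.

Step 4
Reactants: 5 1-[4,6-bis(benzyloxy)-2-hydroxy-3-(hydroxymethyl)phenyl]ethanone; 6 2-methylprop-1-enylboronic acid pinacol ester
Product: 8 1-[(3R)-5,7-bis(benzyloxy)-2,2-dimethyl-3-(4,4,5,5-tetramethyl-1,3,2-dioxaborolan-2-yl)-3,4-dihydro-2H-chromen-8-yl]ethanone, via ortho-quinone methide 7 (not isolated)
Conditions: [Cu((S,S)-t-Bu-box)](SbF6)2 (10 mol %), 6 (3 equiv), 4 Å MS, CH2Cl2, argon, slow addition of 5, −40 to 0 °C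
Reagents that add atoms: none
Why: Proposed new method: copper(II) binds the phenol oxygen and the C8 acetyl oxygen of 5, the acidified phenol proton passes to the benzylic hydroxyl and water leaves, so quinone methide 7 forms as a cationic two-point chelate; the alkene of 6 then attacks the methide carbon C4 through its boron-bearing carbon, positive charge builds on the dimethyl-substituted carbon (tertiary, and β to boron so stabilised by the C–B σ bond), and the copper-bound phenoxide O1 collapses onto it as the arene is regained, an asynchronous inverse-demand oxa-Diels–Alder reaction. The closest known reaction types are catalytic asymmetric [4+2] cycloadditions of ortho-quinone methides with alkenes and copper(II) bis(oxazoline) catalysis of chelating oxa-dienes such as alkylidene 1,3-dicarbonyls and unsaturated α-keto esters; an alkenylboronate as the 2π partner with boron retained has not been shown. The dihydropyran ring (O1, C2, C3, C4, C4a, C8a) is closed by the cycloaddition itself, C3–C4 first and O1–C2 second by intramolecular capture of the tertiary cation by the phenoxide. The only new stereocentre, C3, is controlled by the catalyst: the tert-butyl groups of the ligand shield one face of the planar chelated heterodiene and the bulky Bpin group is expected to point away from diene and ligand (exo), so a single enantiotopic face of the alkene is bonded. The step needs regioselectivity (gem-dimethyl carbon on O1, boron on C3), which the tertiary cation character secures; enantiofacial selectivity, which rests on the acetyl/carbonyl chelate; and ring closure in preference to loss of boron from the β-boryl cation (which would give the C-prenylated phenol), which the non-nucleophilic counter-ion, the sieves, the base-free medium and the low temperature are chosen to favour.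

Step 5
Reactants: 8 1-[(3R)-5,7-bis(benzyloxy)-2,2-dimethyl-3-(4,4,5,5-tetramethyl-1,3,2-dioxaborolan-2-yl)-3,4-dihydro-2H-chromen-8-yl]ethanone
Product: 9 1-[(3R)-5,7-bis(benzyloxy)-3-hydroxy-2,2-dimethyl-3,4-dihydro-2H-chromen-8-yl]ethanone
Conditions: NaBO3·4H2O (4 equiv), THF/H2O 1:1, 0 °C to rt
Reagents that add atoms: sodium perborate (NaBO3·4H2O), [Na+].[Na+].O[B-]1(O)OO[B-](O)(O)OO1
Why: Oxidation of an alkylboronic ester by perborate; the peroxide adds to boron and C3 migrates from boron to oxygen with retention, so the 3R configuration is carried over, while the buffered medium and the absence of a free phenol should spare the acetyl group from Dakin-type oxidation.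

Step 6
Reactants: 9 1-[(3R)-5,7-bis(benzyloxy)-3-hydroxy-2,2-dimethyl-3,4-dihydro-2H-chromen-8-yl]ethanone
Product: 10 1-[(3R)-3,5,7-trihydroxy-2,2-dimethyl-3,4-dihydro-2H-chromen-8-yl]ethanone
Conditions: H2 (1 atm), 10% Pd/C, EtOAc/MeOH, rt
Reagents that add atoms: none
Why: Catalytic hydrogenolysis of benzyl aryl ethers; the electron-rich, hydrogen-bonded aryl ketone and the non-benzylic C3 carbinol should be untouched at 1 atm, and no alkene is yet present.

Step 7
Reactants: 10 1-[(3R)-3,5,7-trihydroxy-2,2-dimethyl-3,4-dihydro-2H-chromen-8-yl]ethanone; 11 geranyl bromide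
Product: 12 1-[(3R)-5-{[(2E)-3,7-dimethylocta-2,6-dien-1-yl]oxy}-3,7-dihydroxy-2,2-dimethyl-3,4-dihydro-2H-chromen-8-yl]ethanone
Conditions: geranyl bromide (1.05 equiv), K2CO3 (1.1 equiv), acetone, rt, dark
Reagents that add atoms: none
Why: Site-selective Williamson etherification; the C5 phenol (para to the acetyl, not hydrogen-bonded) is the most acidic and nucleophilic hydroxyl, the C7 phenol is locked in a hydrogen bond to the acetyl and the secondary alcohol is not deprotonated by carbonate, while SN2 at the primary allylic bromide keeps the E geometry.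

Compound list
1 | 2,4,6-trihydroxyacetophenone (phloroacetophenone) | CC(=O)c1c(O)cc(O)cc1O | starting material
2 | benzyl bromide | BrCc1ccccc1 | starting material
3 | 1-[2,4-bis(benzyloxy)-6-hydroxyphenyl]ethanone | CC(=O)c1c(OCc2ccccc2)cc(OCc2ccccc2)cc1O | intermediate
4 | 1-[4,6-bis(benzyloxy)-3-formyl-2-hydroxyphenyl]ethanone | CC(=O)c1c(OCc2ccccc2)cc(OCc2ccccc2)c(C=O)c1O | intermediate
5 | 1-[4,6-bis(benzyloxy)-2-hydroxy-3-(hydroxymethyl)phenyl]ethanone | CC(=O)c1c(OCc2ccccc2)cc(OCc2ccccc2)c(CO)c1O | intermediate
6 | 2-methylprop-1-enylboronic acid pinacol ester | CC(C)=CB1OC(C)(C)C(C)(C)O1 | starting material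
7 | 2-acetyl-3,5-bis(benzyloxy)-6-methylidenecyclohexa-2,4-dien-1-one (ortho-quinone methide, copper-bound) | CC(=O)C1=C(OCc2ccccc2)C=C(OCc2ccccc2)C(=C)C1=O | intermediate
8 | 1-[(3R)-5,7-bis(benzyloxy)-2,2-dimethyl-3-(4,4,5,5-tetramethyl-1,3,2-dioxaborolan-2-yl)-3,4-dihydro-2H-chromen-8-yl]ethanone | CC(=O)c1c(OCc3ccccc3)cc(OCc3ccccc3)c2c1OC(C)(C)[C@H](B3OC(C)(C)C(C)(C)O3)C2 | intermediate
9 | 1-[(3R)-5,7-bis(benzyloxy)-3-hydroxy-2,2-dimethyl-3,4-dihydro-2H-chromen-8-yl]ethanone | CC(=O)c1c(OCc3ccccc3)cc(OCc3ccccc3)c2c1OC(C)(C)[C@H](O)C2 | intermediate
10 | 1-[(3R)-3,5,7-trihydroxy-2,2-dimethyl-3,4-dihydro-2H-chromen-8-yl]ethanone | CC(=O)c1c(O)cc(O)c2c1OC(C)(C)[C@H](O)C2 | intermediate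
11 | geranyl bromide, (2E)-1-bromo-3,7-dimethylocta-2,6-diene | BrC/C=C(\C)CCC=C(C)C | starting material
12 | 1-[(3R)-5-{[(2E)-3,7-dimethylocta-2,6-dien-1-yl]oxy}-3,7-dihydroxy-2,2-dimethyl-3,4-dihydro-2H-chromen-8-yl]ethanone | CC(=O)c1c(O)cc(OC/C=C(\C)CCC=C(C)C)c2c1OC(C)(C)[C@H](O)C2 | target

Total step count: 7. Longest linear sequence: 7 steps (1 → 3 → 4 → 5 → 8 → 9 → 10 → 12).

Steps most likely to fail

1. Step 4 (proposed new method). Three things may go wrong.
   - Boron may be lost from the cationic intermediate, either by alkenyl transfer to C4 or by Lewis-acid ring opening of the β-aryloxy boronate; both end in C-prenylation.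
   - The quinone methide may be consumed by Friedel–Crafts self-condensation through the one unsubstituted ring carbon, between the two benzyloxy groups (C6 in chroman numbering).
   - Facial discrimination of an unfunctionalised alkenylboronate may be poor.

   Fallback by known chemistry, setting out from 3 and returning at 10, so that steps 2 to 6 are bypassed: condensation of 3 with 3-methylbut-2-enal (PhB(OH)2, AcOH, toluene, reflux, Dean–Stark) should give the chromene 1-[5,7-bis(benzyloxy)-2,2-dimethyl-2H-chromen-8-yl]ethanone F1 by ortho-C-alkylation and 6π-electrocyclisation. Jacobsen–Katsuki epoxidation of this 2,2-dimethylchromene with the (R,R)-Mn(salen) catalyst (m-CPBA/NMO, CH2Cl2, −78 °C, chosen over hypochlorite to avoid ring chlorination) should give 1-[(3R,4R)-5,7-bis(benzyloxy)-3,4-epoxy-2,2-dimethyl-3,4-dihydro-2H-chromen-8-yl]ethanone F2. The (R,R) antipode is the one expected by analogy to give the 3R,4R epoxide and is to be confirmed. Hydrogenation of crude F2 (H2, Pd/C, EtOAc/MeOH) should cleave the benzylic C4–O bond, leaving C3 untouched, and both benzyl ethers, giving 10.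

2. Step 2. The strongly chelated magnesium phenoxide may react sluggishly, the acetyl methyl may be hydroxymethylated, and the intermediate benzylic alkoxide of this very electron-rich ring may condense to diarylmethanes before it is oxidised. Fallback, setting out from 3 and returning at 5, so that steps 2 and 3 are both replaced: boron-templated ortho-hydroxymethylation (PhB(OH)2, paraformaldehyde, cat. propionic acid, toluene, reflux, Dean–Stark) should give the cyclic boronate 1-[5,7-bis(benzyloxy)-2-phenyl-4H-1,3,2-benzodioxaborinin-8-yl]ethanone F3. Transesterification with propane-1,3-diol (THF, rt) should release 5 without passing through the aldehyde oxidation level.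

3. Step 7. Site selectivity between the two phenols may be lost, or C-alkylation at C6 of the phloroglucinol-type ring may compete under basic conditions. Fallback, setting out from 10 and returning at 12: Mitsunobu etherification with geraniol (PPh3, DIAD, THF, 0 °C). It runs without a phenoxide, so C-alkylation is suppressed, and it engages only the more acidic, non-chelated C5 phenol as the acid component; the hindered secondary C3 alcohol is a poor alcohol partner. No new intermediate is formed.

Further compounds
F1 | step 4 | 1-[5,7-bis(benzyloxy)-2,2-dimethyl-2H-chromen-8-yl]ethanone | CC(=O)c1c(OCc3ccccc3)cc(OCc3ccccc3)c2c1OC(C)(C)C=C2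
F2 | step 4 | 1-[(3R,4R)-5,7-bis(benzyloxy)-3,4-epoxy-2,2-dimethyl-3,4-dihydro-2H-chromen-8-yl]ethanone | CC(=O)c1c(OCc3ccccc3)cc(OCc3ccccc3)c2c1OC(C)(C)[C@@H]1O[C@H]21
F3 | step 2 | 1-[5,7-bis(benzyloxy)-2-phenyl-4H-1,3,2-benzodioxaborinin-8-yl]ethanone | CC(=O)c1c(OCc2ccccc2)cc(OCc2ccccc2)c2COB(c3ccccc3)Oc12
F0 | step 7 | none | none
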